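**Plan**

- Retrosynthetic cuts, in order: the 4'-O–CH3 bond; both C4a–C5 bonds of rings A; in each side chain C5–C6 (ester carbon), C8–Cl and C7–C8 (acetyl); the two C3–C1' bonds; the diaryl ether C–O bond.
- Forward order: diaryl ether and its bis-boronate; rings C arrive preformed as allomaltol triflate and are joined twice by Suzuki coupling; each 6-methyl group is grown outward to CH(Cl)–CO–CH2–CO2Me; both rings A close in one operation; demethylation.
- Enabling feature: ring A of each isoflavone carries oxygen on C5, C7 and C8a and chlorine on C8. C8–C7–C6–C5 is therefore a chlorinated acetoacetate chain on C8a of a 4-pyranone (ring C), and C4a of that ring can attack the ester carbon.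
- Order within the chain: chlorine enters while the methylene between C8a and the ketone is the only acidic site; the ester carbon follows, so no second active methylene competes for the halogen.
- Stereochemistry: the target has no stereocentres; the chloromethine centres of 9 and 10 are labile, formed as mixtures, and erased on aromatisation.

Key step: step 8

Assumption: allomaltol (5) is taken as a commercial compound; it is also the known zinc/HCl reduction product of chlorokojic acid, itself made from kojic acid with SOCl2.

**Route**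

Step 1
Reactants: 1 5-bromo-2-methoxyphenol; 2 (4-bromophenyl)boronic acid
Product: 3 4-bromo-2-(4-bromophenoxy)-1-methoxybenzene
Conditions: Cu(OAc)2 (1.5 equiv), pyridine (5 equiv), 4 Å molecular sieves, CH2Cl2, air, rt
Reagents that add atoms: none
Why: Chan–Lam O-arylation joins phenol and arylboronic acid at room temperature, where neither aryl bromide reacts, so both bromides remain for the borylation.

Step 2
Reactants: 3 4-bromo-2-(4-bromophenoxy)-1-methoxybenzene
Product: 4 2-{4-methoxy-3-[4-(4,4,5,5-tetramethyl-1,3,2-dioxaborolan-2-yl)phenoxy]phenyl}-4,4,5,5-tetramethyl-1,3,2-dioxaborolane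
Conditions: B2pin2 (2.5 equiv), PdCl2(dppf) (5 mol %), KOAc (6 equiv), 1,4-dioxane, 90 °C
Reagents that add atoms: bis(pinacolato)diboron, CC1(C)OB(OC1(C)C)B1OC(C)(C)C(C)(C)O1
Why: Twofold Miyaura borylation of unhindered aryl bromides with the weak base KOAc should give the bis(pinacol boronate) without competing biaryl formation.

Step 3
Reactants: 5 allomaltol (5-hydroxy-2-methyl-4H-pyran-4-one)
Product: 6 6-methyl-4-oxo-4H-pyran-3-yl trifluoromethanesulfonate
Conditions: Tf2O (1.1 equiv), pyridine (2 equiv), CH2Cl2, −10 → 0 °C
Reagents that add atoms: trifluoromethanesulfonic anhydride, O=S(=O)(OS(=O)(=O)C(F)(F)F)C(F)(F)F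
Why: O-sulfonylation of the acidic enolic hydroxyl is the standard way to turn 5-hydroxy-4-pyranones of the kojic acid family into cross-coupling electrophiles.

Step 4
Reactants: 4 the bis(pinacol boronate); 6 6-methyl-4-oxo-4H-pyran-3-yl trifluoromethanesulfonate (2.3 equiv)
Product: 7 1-methoxy-4-(6-methyl-4-oxo-4H-pyran-3-yl)-2-[4-(6-methyl-4-oxo-4H-pyran-3-yl)phenoxy]benzene
Conditions: PdCl2(dppf) (6 mol %), K3PO4 (4 equiv), 1,4-dioxane/H2O 10:1, 80 °C
Reagents that add atoms: none
Why: Twofold Suzuki–Miyaura coupling of the electron-poor pyranonyl triflate with the arylboronates forms both C3–C1' bonds, and the mild phosphate base spares triflate and pyranone rings.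

Step 5
Reactants: 7 the bis(6-methyl-4-pyranone)
Product: 8 1-methoxy-4-[4-oxo-6-(2-oxopropyl)-4H-pyran-3-yl]-2-{4-[4-oxo-6-(2-oxopropyl)-4H-pyran-3-yl]phenoxy}benzene
Conditions: LiN(SiMe3)2 (2.5 equiv), THF, −78 °C; MeC(O)N(OMe)Me (2.6 equiv), −78 → −20 °C; AcOH quench
Reagents that add atoms: N-methoxy-N-methylacetamide, CC(=O)N(C)OC
Why: Lateral (vinylogous) deprotonation of the 6-methyl groups gives dienolates that are C-acylated at the exocyclic carbon by the Weinreb amide, whose chelated tetrahedral adduct prevents over-addition and keeps the acidic product masked until the quench.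

Step 6
Reactants: 8 the bis(acetonyl) pyranone
Product: 9 4-[6-(1-chloro-2-oxopropyl)-4-oxo-4H-pyran-3-yl]-2-{4-[6-(1-chloro-2-oxopropyl)-4-oxo-4H-pyran-3-yl]phenoxy}-1-methoxybenzene (mixture of diastereomers at the two chloromethine carbons, configuration not controlled)
Conditions: NCS (2.05 equiv), Et3N (0.1 equiv), CH2Cl2, 0 °C
Reagents that add atoms: N-chlorosuccinimide, O=C1CCC(=O)N1Cl
Why: Electrophilic α-chlorination of an active methylene: the CH2 between the ketone and pyranone C6 is a vinylogous 1,3-dicarbonyl position and the only readily enolised site, so one chlorine per arm should enter exactly at the future C8; the new centres are formed without control and do not matter.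

Step 7
Reactants: 9 the bis(α-chloro ketone)
Product: 10 dimethyl diester, 4-[6-(1-chloro-4-methoxy-2,4-dioxobutyl)-4-oxo-4H-pyran-3-yl]-2-{4-[6-(1-chloro-4-methoxy-2,4-dioxobutyl)-4-oxo-4H-pyran-3-yl]phenoxy}-1-methoxybenzene (mixture of diastereomers and keto/enol tautomers)
Conditions: LiN(iPr)2 (6.6 equiv), THF, −78 → −40 °C; (MeO)2CO (4 equiv), −78 → −20 °C; AcOH, −78 °C
Reagents that add atoms: dimethyl carbonate, COC(=O)OC
Why: Claisen-type carbomethoxylation of a ketone 1,3-dianion: after the chloromethine is deprotonated, a second equivalent of amide base removes a methyl proton and the more reactive terminal carbanion is C-acylated, while chlorine sits on an sp2 carbon of the polyanion (no Favorskii-type chloride loss) and the cold acid quench returns the keto ester before it can cyclise.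

Step 8
Reactants: 10 the bis[6-(1-chloro-4-methoxy-2,4-dioxobutyl)-4-pyranone]
Product: 11 4'-O-methylbisoflavolin M, 8-chloro-3-{4-[5-(8-chloro-5,7-dihydroxy-4-oxo-4H-chromen-3-yl)-2-methoxyphenoxy]phenyl}-5,7-dihydroxy-4H-chromen-4-one
Conditions: DBU (8 equiv), THF, 0 → 45 °C; then 1 M HCl
Reagents that add atoms: none
Why: DBU removes the chloromethine proton of each arm, which is flanked by the ketone, by chlorine and, through C8a, by the vinylogous pyranone carbonyl, and the resulting extended enolate (delocalised over C8, C8a, C4a and the C4 oxygen) adds through C4a to the ester carbonyl; methoxide is expelled and loss of the C4a and C6 protons in two enolisations leaves the 5,7-dihydroxy-8-chloro benzene ring. The closest known reaction type is the biomimetic intramolecular Claisen (Dieckmann-type) cyclisation and aromatisation of β-polycarbonyl chains anchored on a pyrone, the laboratory counterpart of polyketide folding to phloroglucinol rings. Each of the two new six-membered carbocycles (rings A) closes in the 6-(enolexo)-exo-trig mode, one C4a–C5 bond per arm. No stereocentre is created; the two labile chloromethine centres of 10 become sp2 carbons, so the diastereomer mixture converges on one product. The step needs the Claisen closure to be the only cyclisation and the chlorine to finish at C8: the single ester carbonyl lies six atoms from the only ring nucleophile C4a, attack through C8 would give a four-membered ring, no chain carbonyl is placed for an aldol closure, and the chlorinated carbon is bonded to C8a from the outset. A non-nucleophilic amidine base is chosen so that the activated C–Cl bond, vinylic once deprotonated, is not displaced before it has become an aryl chloride.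

Step 9
Reactants: 11 4'-O-methylbisoflavolin M
Product: 12 bisoflavolin M, 8-chloro-3-{4-[5-(8-chloro-5,7-dihydroxy-4-oxo-4H-chromen-3-yl)-2-hydroxyphenoxy]phenyl}-5,7-dihydroxy-4H-chromen-4-one
Conditions: BBr3 (10 equiv), CH2Cl2, −78 °C → rt; MeOH, then H2O
Reagents that add atoms: none
Why: Lewis-acid ether cleavage with BBr3 removes the single aryl methyl ether, while the diaryl ether, the aryl chlorides and the chelated 5-hydroxy-4-pyranone units are inert to the reagent.

**Compound list**

1 | 5-bromo-2-methoxyphenol | COc1ccc(Br)cc1O | starting material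
2 | (4-bromophenyl)boronic acid | OB(O)c1ccc(Br)cc1 | starting material
3 | 4-bromo-2-(4-bromophenoxy)-1-methoxybenzene | COc1ccc(Br)cc1Oc1ccc(Br)cc1 | intermediate
4 | 2-{4-methoxy-3-[4-(4,4,5,5-tetramethyl-1,3,2-dioxaborolan-2-yl)phenoxy]phenyl}-4,4,5,5-tetramethyl-1,3,2-dioxaborolane | COc1ccc(B2OC(C)(C)C(C)(C)O2)cc1Oc1ccc(B2OC(C)(C)C(C)(C)O2)cc1 | intermediate
5 | allomaltol (5-hydroxy-2-methyl-4H-pyran-4-one) | Cc1cc(=O)c(O)co1 | starting material
6 | 6-methyl-4-oxo-4H-pyran-3-yl trifluoromethanesulfonate | Cc1cc(=O)c(OS(=O)(=O)C(F)(F)F)co1 | intermediate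
7 | 1-methoxy-4-(6-methyl-4-oxo-4H-pyran-3-yl)-2-[4-(6-methyl-4-oxo-4H-pyran-3-yl)phenoxy]benzene | Cc1cc(=O)c(-c2ccc(Oc3cc(-c4coc(C)cc4=O)ccc3OC)cc2)co1 | intermediate
8 | 1-methoxy-4-[4-oxo-6-(2-oxopropyl)-4H-pyran-3-yl]-2-{4-[4-oxo-6-(2-oxopropyl)-4H-pyran-3-yl]phenoxy}benzene | CC(=O)Cc1cc(=O)c(-c2ccc(Oc3cc(-c4coc(CC(C)=O)cc4=O)ccc3OC)cc2)co1 | intermediate
9 | 4-[6-(1-chloro-2-oxopropyl)-4-oxo-4H-pyran-3-yl]-2-{4-[6-(1-chloro-2-oxopropyl)-4-oxo-4H-pyran-3-yl]phenoxy}-1-methoxybenzene, chloromethine centres unspecified | CC(=O)C(Cl)c1cc(=O)c(-c2ccc(Oc3cc(-c4coc(C(Cl)C(C)=O)cc4=O)ccc3OC)cc2)co1 | intermediate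
10 | 4-[6-(1-chloro-4-methoxy-2,4-dioxobutyl)-4-oxo-4H-pyran-3-yl]-2-{4-[6-(1-chloro-4-methoxy-2,4-dioxobutyl)-4-oxo-4H-pyran-3-yl]phenoxy}-1-methoxybenzene, chloromethine centres unspecified | COC(=O)CC(=O)C(Cl)c1cc(=O)c(-c2ccc(Oc3cc(-c4coc(C(Cl)C(=O)CC(=O)OC)cc4=O)ccc3OC)cc2)co1 | intermediate
11 | 4'-O-methylbisoflavolin M | O=c1c(-c2ccc(Oc3cc(-c4coc5c(Cl)c(O)cc(O)c5c4=O)ccc3OC)cc2)coc2c(Cl)c(O)cc(O)c12 | intermediate
12 | bisoflavolin M | O=c1c(-c2ccc(Oc3cc(-c4coc5c(Cl)c(O)cc(O)c5c4=O)ccc3O)cc2)coc2c(Cl)c(O)cc(O)c12 | target

**Count and risks**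

Total step count: 9. Longest linear sequence: 8 steps (steps 1, 2, 4, 5, 6, 7, 8, 9 from compound 1); step 3 is the one-step side branch.

Steps most likely to fail:

Step 7. Proton transfer from the newly formed β-keto ester to unreacted dianion, together with some O-acylation, may stall the carbomethoxylation and leave mixtures of homologated and unchanged arms. The fallback sets out from 9: the same polyanion is trapped with gaseous CO2, which adds faster than protons are exchanged and tolerates the excess amide base, to give the bis(β-keto acid) F1. F1 is then esterified cold with trimethylsilyldiazomethane in toluene/MeOH, which comes back to the route at 10.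

Step 8. Attack of the strongly delocalised enolate on a methyl ester may be slow, so that displacement of the activated chloride (O-alkylation by the keto ester enolate to a furanone, or intermolecular alkylation) competes with ring closure. The fallback sets out from 9: the polyanion is acylated with diphenyl carbonate in place of dimethyl carbonate to give the bis(phenyl β-keto ester) F2. Its better leaving group should allow the same C4a–C5 closure with Et3N in CH2Cl2 at or below room temperature, coming back at 11.

Step 6. A second chlorination of the more acidic monochloride, or attack of the chlorinating agent on the electron-rich ring B, may erode the one-chlorine-per-arm outcome. The fallback sets out from 8: Regitz diazo transfer (4-acetamidobenzenesulfonyl azide, DBU, MeCN) onto the active methylene gives the bis(α-diazo ketone) F3. Anhydrous HCl in 1,4-dioxane at 0 °C then protonates the diazo carbon and delivers chloride with loss of nitrogen, so exactly one chlorine is placed on each carbon, coming back at 9.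

**Further compounds**

F1 | step 7 | 4-chloro-4-{5-[4-(5-{6-[3-carboxy-1-chloro-2-oxopropyl]-4-oxo-4H-pyran-3-yl}-2-methoxyphenoxy)phenyl]-4-oxo-4H-pyran-2-yl}-3-oxobutanoic acid, the bis(β-keto acid) | OC(=O)CC(=O)C(Cl)c1cc(=O)c(-c2ccc(Oc3cc(-c4coc(C(Cl)C(=O)CC(=O)O)cc4=O)ccc3OC)cc2)co1
F2 | step 8 | diphenyl ester analogue of 10, the bis(phenyl 4-chloro-3-oxo-4-pyranonylbutanoate) | O=C(CC(=O)C(Cl)c1cc(=O)c(-c2ccc(Oc3cc(-c4coc(C(Cl)C(=O)CC(=O)Oc5ccccc5)cc4=O)ccc3OC)cc2)co1)Oc1ccccc1
F3 | step 6 | 4-[6-(1-diazo-2-oxopropyl)-4-oxo-4H-pyran-3-yl]-2-{4-[6-(1-diazo-2-oxopropyl)-4-oxo-4H-pyran-3-yl]phenoxy}-1-methoxybenzene | CC(=O)C(=[N+]=[N-])c1cc(=O)c(-c2ccc(Oc3cc(-c4coc(C(=[N+]=[N-])C(C)=O)cc4=O)ccc3OC)cc2)co1
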